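Subtraction comes first: by 6.00 h the birch run has lost L = 5.80% of its substrate and the ash run L = 9.10%, while target reads 2.7% and 4.7%.

| setting | birch | ash | summer | dusk | autumn |
|---|---|---|---|---|---|
| substrate | 0.12 M | 0.12 M | 0.12 M | 0.12 M | 0.12 M |
| partner | 0.063 M | 0.26 M | 0.0500 M | 0.100 M | 0.200 M |
| second reagent | 0.36 M | 0.36 M | 0.360 M | 0.360 M | 0.360 M |
| remark | run made earlier | run made earlier |  |  |  |
| time |  |  | 8.0 h | 8.0 h | 8.0 h |

| run | time / h | target / % | substrate / % |
|---|---|---|---|
| birch | 0.667 | 0 | 96.8 |
| birch | 2.00 | 1.0 | 94.7 |
| birch | 4.00 | 2.2 | 94.9 |
| birch | 6.00 | 2.7 | 94.2 |
| ash | 0.667 | 0.2 | 93.5 |
| ash | 2.00 | 1.6 | 92.3 |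
| ash | 4.00 | 3.0 | 91.3 |
| ash | 6.00 | 4.7 | 90.9 |

(each reading ± 0.3 percentage points)

* amount of target at the end, in percent of the substrate charged for summer, dusk, autumn, in this order
* the shape of the row from first to last (rises all the way / falls all the way / hardly changes / rises, then falls / falls, then rises)

- on the list of suspects stand: substrate + partner -> intermediate; second reagent + intermediate -> target; 2 partner -> self-condensation product
- "hardly changes" means that all values lie within two and a half points (for a concentration: within two and a half percent of the largest)

Two chemists dispute the row. The first calls partner the limiting reagent in summer and dusk, as both charges lie below the substrate's 0.12 M, and lets target follow the charge. Birch target, carried linearly in time and scaled by charge, gives him 2.86% for summer and twice that, 5.71%, for dusk. That gap of 2.8 percentage points already leaves the margin, so his row rises. He sets the ash run aside, since its partner charge exceeds the substrate's.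

The second takes self-condensation, second order in partner, as the fast step and reckons with what it leaves free for capture, which she expects to grow with the logarithm of the charge. Her quantity is the capture slope s, the substrate lost per e-fold of partner charged, with the substrate and second reagent charges held fixed. Read from the two runs, s = 2.3 points per e-fold, a reading with the scatter of its sources. From summer to autumn this gives a gap in substrate lost of 3.2 points. Taking capture as early and the intermediate's decay as first order, the ash readings give a rate κ = 0.121 /h. So she reckons that a share φ = 62.0% of the lost substrate is target at 8.0 h, and she estimates the spread of the row as W = φ × gap = 2 points, inside the margin.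

That reckoning is separate from the forecast, which sides with her by interpolation: 3.5%, 4.6%, 5.8%, hardly changes, a spread of 2.3 points, with the words “either way the response is shallow”.

The flask gives 3.66%, 4.49% and 5.33%: hardly changes, with a spread of 1.7 points against W = 2 points.

    substrate + partner → intermediate (k = 0.0500 /M/min)
    second reagent + intermediate → target (k = 0.00700 /M/min)
    2 partner → self-condensation product (k = 1.30 /M/min)

At the start of summer partner goes to self-condensation 22 times as fast as to capture, and the first chemist's proportion belongs where that ratio lies far below one. The slope also reaches a further state: at 80.0 h, with intermediate at 0%, summer holds 5.90% target, so s predicts 7.52% for dusk, which stands at 7.13%.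

The data were generated by integration for substances that don't exist.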